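Start from a ratio of two rates for D: the rate at which J catches it to give G, over the rate at which it turns into L on its own. The first grows with the amount of J and the second doesn't, so you can name the J concentration at which they are equal, and a share J/(J+S) of D then becomes G.

| flask | J | D | remark | time |
|---|---|---|---|---|
| eta | 0.73 M | 1.1 equiv | run made earlier |  |
| beta | 2 M | 0.68 equiv | run made earlier |  |
| south-east | 0.60 M | 1.10 equiv |  | 4.0 h |
| north-east | 0.50 M | 3.30 equiv |  | 4.0 h |
| west | 1.0 M | 0.280 equiv |  | 4.0 h |
| north | 2.0 M | 1.10 equiv |  | 4.0 h |

- eta (time / min: G / %, J / %): 25.0: 18, 83; 50.0: 22, 70; 80.0: 26, 61; 90.0: 25, 65; 120: 27, 61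
- beta (time / min: G / %, J / %): 10.0: 12, 84; 20.0: 18, 72; 30.0: 23, 65; 60.0: 28, 54; 120: 34, 47

(each reading ± 2 percentage points)

- percent here means J units held: one X counts as two
- what is said of G includes X
- what was read earlier has a scatter of 2 percentage points, one standard deviation
- reactions considered so far: J + D -> G; D -> L; J + G <-> X
- in an amount of G, one X counts as one G

* all flasks from highest to lowest amount of G, in percent of the J charged, at 4.0 h (south-east / north-east / west / north)
* the same order at 12 min (south-east / north-east / west / north)
* the amount of G, in percent of the J charged of the flask you put first, at 4.0 h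
* the amount of G, in percent of the J charged of the flask you put last, at 4.0 h

You can read S from the earlier runs. The eta run ends at 27% of G from 1.1 equiv of D, a share of 24.5%, with J near 0.511 M at 50.0 min; that gives 1.57 M. The beta run ends at 34% from 0.68 equiv, a share of 50.0%, with J near 1.30 M at 30.0 min; that gives 1.30 M. As a reading with its scatter, the crossover S, the J concentration at which the two rates are equal, is about 1.44 M.

For north-east, I take J at 0.7 of its charge on average, 0.350 M, so my own reckoning gives 64.7% of G.

The forecast says “G plateaus because D is lost to L” and uses a crossover of 1.6 M. It gives north-east > north > south-east > west at 4.0 h and north > north-east > south-east > west at 12 min, with 51% on top and 10.5% at the bottom, so its top stands lower than mine.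

The flask gives north-east > north > south-east > west at 4.0 h and north > north-east > south-east > west at 12 min, with 59.9% in north-east and 11.7% in west.

    J + D → G (k = 0.620 M⁻¹ h⁻¹)
    D → L (k = 0.780 h⁻¹)
    J + G ⇌ X, settled at all times (K = 1.00 M⁻¹)

In north-east, D goes to L 4.7 times as fast as to G at 0.718 h, and 7.9 times as fast at 4.00 h. My S over my mean J gave 4.11 for that ratio. Now take the neighbour of north-east charged with 1.30 equiv of D, where J ends at 62.2%: J midway between start and end is 0.406 M, S then gives an estimate of 28.6% of G, and that flask holds 30.5%.

Readings and results are calculated for an exercise.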